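**Retrosynthetic overview**

- Numbering: lactone ring O1–C2(=O)–C3=C4(OMe)–C5–C6, fused at C5–C6 to cyclobutane C5–C6–C8–C7 (C7 aryl, C8 pyranonyl). C5 (next to the carboxyl-level C4) and C7 (benzylic) are adjacent and both radical-stabilised, so the C5–C7 bond is made by cutting nitrogen out of a pyrrolidine N–C5–C6–C8–C7.
- Ring 1 (pyrrolidine): endo azomethine ylide [3+2] of a glycinate aldimine (C5–N–C7) onto a (Z)-2-silyloxybutenedioate (C6=C8). The extra ester on C6 activates the otherwise donor-deactivated enol ether and is the latent styryl carbon. C8 is then epimerised.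
- Ring 2 (cyclobutane): N-amination, loss of N2, 1,4-biradical closure of C5–C7.
- Ring 3 (2-pyranone on C8): methyl ester + acetoacetate dianion, acylketene cyclisation, O-methylation. Ring 4 (dihydropyranone): C5 acid → acylketene → lactonisation onto the C6 hydroxyl, O-methylation.
- Last: C6 benzyl ester → aldehyde → Julia–Kocienski styryl, then desilylation.

Key step: step 7

Remark: 1,3-dicarbonyl compounds are drawn as keto tautomers, the locants of the overview are used for all intermediates, and in step 5 the ligand antipode is taken that gives the enantiomer drawn.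

**Step 1**
Reactants: 1 4-hydroxybenzaldehyde
Product: 2 4-[(triisopropylsilyl)oxy]benzaldehyde
Conditions: iPr3SiCl, imidazole, DMF, rt
Reagents that add atoms: chlorotriisopropylsilane CC(C)[Si](Cl)(C(C)C)C(C)C
Why: Imidazole-promoted O-silylation of the phenol; the triisopropylsilyl ether is chosen because it should withstand ammonia in hot trifluoroethanol, amidine base, carbonate and trifluoroacetic acid in later steps.

**Step 2**
Reactants: 2 4-[(triisopropylsilyl)oxy]benzaldehyde; 3 tert-butyl glycinate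
Product: 4 tert-butyl N-[(E)-4-(triisopropylsilyloxy)benzylidene]glycinate
Conditions: MgSO4, CH2Cl2, rt
Reagents that add atoms: none
Why: Imine condensation driven by the drying agent gives the (E)-aldimine that is the azomethine ylide precursor (C7–N–C5).

**Step 3**
Reactants: 5 methyl acetate; 6 dibenzyl oxalate
Product: 8 1-benzyl 4-methyl 2-oxobutanedioate, via lithium enolate of methyl acetate 7 (not isolated)
Conditions: LiN(iPr)2, THF, −78 °C; then 6, −78 °C; aq. HCl
Reagents that add atoms: none
Why: Crossed Claisen condensation of an ester enolate with a non-enolisable oxalate, the chelated tetrahedral adduct preventing a second addition; it puts the benzyl ester on the future C6 and the methyl ester on the future C8.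

**Step 4**
Reactants: 8 1-benzyl 4-methyl 2-oxobutanedioate
Product: 9 1-benzyl 4-methyl (2Z)-2-[(triethylsilyl)oxy]but-2-enedioate
Conditions: Et3SiOSO2CF3, Et3N, CH2Cl2, 0 °C
Reagents that add atoms: triethylsilyl trifluoromethanesulfonate CC[Si](CC)(CC)OS(=O)(=O)C(F)(F)F
Why: O-silylation of the hydrogen-bonded Z enol of the oxaloacetate (silyl enol ether formation) should give the Z isomer, with the silyloxy group cis to the CH–CO2Me ester, the geometry that puts oxygen endo in step 5.

**Step 5**
Reactants: 4 tert-butyl N-[(E)-4-(triisopropylsilyloxy)benzylidene]glycinate; 9 1-benzyl 4-methyl (2Z)-2-[(triethylsilyl)oxy]but-2-enedioate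
Product: 10 3-benzyl 2-tert-butyl 4-methyl 3-(triethylsilyloxy)-5-[4-(triisopropylsilyloxy)phenyl]pyrrolidine-2,3,4-tricarboxylate (endo adduct; C8 ester cis to aryl)
Conditions: AgOAc (5 mol %), (S)-QUINAP (5.5 mol %), iPr2NEt (10 mol %), THF, −20 °C to rt
Reagents that add atoms: none
Why: Catalytic asymmetric azomethine ylide 1,3-dipolar cycloaddition (Michael–Mannich on the N,O-chelated silver ylide): the glycine carbon adds to the oxygen-bearing carbon, the electrophilic terminus of 2-alkoxybutenedioates, with the second ester supplying the activation that a lone β-silyloxy acrylate lacks; the W-shaped ylide gives the 2,5-cis ring, the endo transition state places the C8 ester and the silyloxy group cis to it on the face of the C5 ester and C7 aryl, and the chiral phosphine sets the absolute configuration of C5, C6, C7 and C8.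

**Step 6**
Reactants: 10 endo pyrrolidine triester
Product: 11 3-benzyl 2-tert-butyl 4-methyl 3-(triethylsilyloxy)-5-[4-(triisopropylsilyloxy)phenyl]pyrrolidine-2,3,4-tricarboxylate (C8 epimer; C8 ester trans to aryl)
Conditions: DBU (0.5 equiv), toluene, 50 °C
Reagents that add atoms: none
Why: Thermodynamic epimerisation through the methyl ester enolate moves the C8 ester off the face it shares with the C7 aryl and C6 silyloxy groups (the usual endo to 4,5-trans isomerisation of such cycloadducts), while C5, an α-amino tert-butyl ester in the favoured 2,5-cis arrangement, should stay.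

**Step 7**
Reactants: 11 2,5-cis pyrrolidine triester
Product: 14 1-benzyl 2-tert-butyl 4-methyl 1-(triethylsilyloxy)-3-[4-(triisopropylsilyloxy)phenyl]cyclobutane-1,2,4-tricarboxylate, via 1,1-diazene 12 (not isolated), via 1,4-biradical 13 (not isolated)
Conditions: PhI(OH)OTs (2.5 equiv), NH2CO2NH4 (8 equiv), CF3CH2OH, 80 °C
Reagents that add atoms: none
Why: PhI(OH)OTs and ammonia (from ammonium carbamate) form an iminoiodane that transfers NH to the ring nitrogen and, after a second oxidation, gives 1,1-diazene 12, which loses N2 to the singlet 1,4-biradical 13 with radical sites on C5 (α to the tert-butyl ester) and C7 (benzylic). The closest known reaction is the stereoretentive iodonitrene contraction of 2-carboxylate-5-aryl pyrrolidines from azomethine ylide cycloadditions to cyclobutanes, which tolerates an adjacent quaternary centre. The cyclobutane C5–C6–C8–C7 is closed by intramolecular radical–radical recombination of the 1,4-biradical (C5–C7 bond), a ring contraction and not a polar or chain cyclisation. C5 and C7 are the two new ring stereocentres and keep the cis relation they had across nitrogen, because recombination of the singlet pair is faster than rotation about C5–C6 or C7–C8, so both are controlled by the 2,5-cis configuration of 11; C6 and C8 are not touched. The step needs closure to outrun β-scission of C6–C8 (to a cinnamate and a silyloxybutenedioate) and N-amination to outrun arene oxidation and ester ammonolysis; the ester and aryl stabilisation of the two radicals, the singlet state, the hindered esters and the silyl-protected phenol are what the substrate offers for this.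

**Step 8**
Reactants: 14 cyclobutane triester; 15 tert-butyl acetoacetate
Product: 17 1-benzyl 2-tert-butyl 4-(5-tert-butoxy-3,5-dioxopentanoyl)-1-(triethylsilyloxy)-3-[4-(triisopropylsilyloxy)phenyl]cyclobutane-1,2-dicarboxylate, via dilithium dianion of tert-butyl acetoacetate 16 (not isolated)
Conditions: 15, LiN(iPr)2 (2 equiv per 15; 3 equiv dianion), THF, 0 °C; then 14, 0 °C to rt; aq. HCl
Reagents that add atoms: none
Why: Claisen acylation of the γ-carbon of the acetoacetate dianion by the least hindered ester (the C8 methyl ester); the quaternary benzyl ester and the tert-butyl ester are shielded, the C6 oxygen is silylated so no retro-aldol opening can start, and the dianion is too weak a base to enolise the ring esters.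

**Step 9**
Reactants: 17 triketo ester
Product: 19 1-benzyl 2-tert-butyl 4-(4-hydroxy-2-oxo-2H-pyran-6-yl)-1-(triethylsilyloxy)-3-[4-(triisopropylsilyloxy)phenyl]cyclobutane-1,2-dicarboxylate, via acylketene 18 (not isolated)
Conditions: toluene, 110 °C
Reagents that add atoms: none
Why: Thermolysis of the tert-butyl β-keto ester expels tert-butanol to give acylketene 18, which is captured by the enol oxygen of the ketone on C8 (acylketene cyclisation to a 4-hydroxy-2-pyranone) under neutral conditions that should leave C8 and the simple tert-butyl ester alone.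

**Step 10**
Reactants: 19 hydroxypyranone
Product: 20 1-benzyl 2-tert-butyl 4-(4-methoxy-2-oxo-2H-pyran-6-yl)-1-(triethylsilyloxy)-3-[4-(triisopropylsilyloxy)phenyl]cyclobutane-1,2-dicarboxylate
Conditions: Me2SO4, K2CO3, acetone, rt
Reagents that add atoms: dimethyl sulfate COS(=O)(=O)OC
Why: O-methylation of the vinylogous acid, which with dimethyl sulfate and carbonate in acetone favours the 4-methoxy-2-pyranone over the 2-methoxy-4-pyranone.

**Step 11**
Reactants: 20 methoxypyranone diester
Product: 21 2-(benzyloxycarbonyl)-2-hydroxy-3-(4-methoxy-2-oxo-2H-pyran-6-yl)-4-[4-(triisopropylsilyloxy)phenyl]cyclobutane-1-carboxylic acid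
Conditions: CF3CO2H/CH2Cl2/H2O (10:10:1), 0 °C to rt
Reagents that add atoms: none
Why: Acidolysis removes the tert-butyl ester (as isobutene) and the tertiary triethylsilyl ether while the benzyl ester, the methoxypyranone and the aryl triisopropylsilyl ether should survive; it is placed before the acid-labile styryl carbinol system exists.

**Step 12**
Reactants: 21 cis-hydroxy acid; 22 Meldrum's acid
Product: 25 benzyl 8-(4-methoxy-2-oxo-2H-pyran-6-yl)-3,5-dioxo-7-[4-(triisopropylsilyloxy)phenyl]-2-oxabicyclo[4.2.0]octane-1-carboxylate, via acyl Meldrum's acid 23 (not isolated), via acylketene 24 (not isolated)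
Conditions: 22, EDC·HCl, DMAP, CH2Cl2, 0 °C to rt; then toluene, 90 °C (dilute)
Reagents that add atoms: none
Why: Carbodiimide C-acylation of Meldrum's acid followed by thermolysis (loss of acetone and CO2) gives acylketene 24, which is trapped by the tertiary C6 hydroxyl (acylketene lactonisation to the six-membered β-keto lactone); only the cis hydroxy acid can close, so the cis ring fusion is secured without base.

**Step 13**
Reactants: 25 β-keto lactone
Product: 26 benzyl 5-methoxy-8-(4-methoxy-2-oxo-2H-pyran-6-yl)-3-oxo-7-[4-(triisopropylsilyloxy)phenyl]-2-oxabicyclo[4.2.0]oct-4-ene-1-carboxylate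
Conditions: Me2SO4, K2CO3, acetone, rt
Reagents that add atoms: dimethyl sulfate COS(=O)(=O)OC
Why: O-methylation of the β-keto lactone enol, the standard way to the 4-methoxy-5,6-dihydro-2-pyranone of kavalactones, using a base too weak to deprotonate C5 and open the lactone.

**Step 14**
Reactants: 26 benzyl ester
Product: 27 5-methoxy-8-(4-methoxy-2-oxo-2H-pyran-6-yl)-3-oxo-7-[4-(triisopropylsilyloxy)phenyl]-2-oxabicyclo[4.2.0]oct-4-ene-1-carboxylic acid
Conditions: H2 (1 atm), Pd/C, EtOAc, rt
Reagents that add atoms: none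
Why: Hydrogenolysis of the benzyl ester, much faster than reduction of the push–pull enol ether and pyranone double bonds, so the reaction is stopped at the acid.

**Step 15**
Reactants: 27 carboxylic acid
Product: 28 1-(hydroxymethyl)-5-methoxy-8-(4-methoxy-2-oxo-2H-pyran-6-yl)-7-[4-(triisopropylsilyloxy)phenyl]-2-oxabicyclo[4.2.0]oct-4-en-3-one
Conditions: BH3·SMe2, THF, 0 °C to rt; MeOH quench
Reagents that add atoms: none
Why: Chemoselective borane reduction of the carboxylic acid through its acyloxyborane; the lactone and pyranone carbonyls, both vinylogous carbonates, are inert to borane.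

**Step 16**
Reactants: 28 primary alcohol
Product: 29 5-methoxy-8-(4-methoxy-2-oxo-2H-pyran-6-yl)-3-oxo-7-[4-(triisopropylsilyloxy)phenyl]-2-oxabicyclo[4.2.0]oct-4-ene-1-carbaldehyde
Conditions: Dess–Martin periodinane, NaHCO3, CH2Cl2, rt
Reagents that add atoms: none
Why: Dess–Martin oxidation of the neopentyl alcohol to a non-enolisable aldehyde under buffered neutral conditions.

**Step 17**
Reactants: 2 4-[(triisopropylsilyl)oxy]benzaldehyde
Product: 30 {4-[(triisopropylsilyl)oxy]phenyl}methanol
Conditions: NaBH4, MeOH, 0 °C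
Reagents that add atoms: none
Why: Borohydride reduction of the aldehyde to the benzylic alcohol.

**Step 18**
Reactants: 30 {4-[(triisopropylsilyl)oxy]phenyl}methanol
Product: 31 1-phenyl-5-({4-[(triisopropylsilyl)oxy]benzyl}sulfanyl)-1H-tetrazole
Conditions: 1-phenyl-1H-tetrazole-5-thiol, PPh3, DIAD, THF, 0 °C to rt
Reagents that add atoms: 1-phenyl-1H-tetrazole-5-thiol Sc1nnnn1-c1ccccc1
Why: Mitsunobu thioetherification of the benzylic alcohol with the acidic tetrazole thiol.

**Step 19**
Reactants: 31 tetrazolyl sulfide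
Product: 32 1-phenyl-5-({4-[(triisopropylsilyl)oxy]benzyl}sulfonyl)-1H-tetrazole
Conditions: (NH4)6Mo7O24·4H2O (cat.), 30% H2O2, EtOH, rt
Reagents that add atoms: hydrogen peroxide OO
Why: Molybdate-catalysed peroxide oxidation of the sulfide to the sulfone, which leaves the aryl silyl ether intact.

**Step 20**
Reactants: 29 aldehyde; 32 tetrazolyl sulfone
Product: 34 bis(triisopropylsilyl) ether of the target, via potassium sulfonyl carbanion 33 (not isolated)
Conditions: 32, KN(SiMe3)2, THF, −78 °C; then 29, −78 °C to rt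
Reagents that add atoms: none
Why: Julia–Kocienski olefination (carbanion addition, Smiles rearrangement, loss of SO2 and tetrazolone) should give the E styrene; the sulfonyl carbanion is far less basic than a benzylphosphonate anion, so C5–H (whose removal would open the lactone by elimination) and C8–H should not be touched.

**Step 21**
Reactants: 34 bis-silyl ether
Product: 35 (1R,6S,7S,8S)-7-(4-hydroxyphenyl)-1-[(E)-2-(4-hydroxyphenyl)ethenyl]-5-methoxy-8-(4-methoxy-2-oxo-2H-pyran-6-yl)-2-oxabicyclo[4.2.0]oct-4-en-3-one (CNP0228336.2)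
Conditions: Bu4NF, AcOH, THF, 0 °C
Reagents that add atoms: none
Why: Fluoride cleavage of both aryl silyl ethers, buffered with acetic acid so that no phenoxide forms that could expel the allylic lactone oxygen through the styrene.

**Compound list**

1 | 4-hydroxybenzaldehyde | O=Cc1ccc(O)cc1 | starting material
2 | 4-[(triisopropylsilyl)oxy]benzaldehyde | CC(C)[Si](C(C)C)(C(C)C)Oc1ccc(C=O)cc1 | intermediate
3 | tert-butyl glycinate | NCC(=O)OC(C)(C)C | starting material
4 | tert-butyl N-[(E)-4-(triisopropylsilyloxy)benzylidene]glycinate | CC(C)(C)OC(=O)C/N=C/c1ccc(O[Si](C(C)C)(C(C)C)C(C)C)cc1 | intermediate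
5 | methyl acetate | CC(=O)OC | starting material
6 | dibenzyl oxalate | O=C(OCc1ccccc1)C(=O)OCc1ccccc1 | starting material
7 | lithium enolate of methyl acetate (not isolated) | [Li+].C=C([O-])OC | intermediate
8 | 1-benzyl 4-methyl 2-oxobutanedioate | COC(=O)CC(=O)C(=O)OCc1ccccc1 | intermediate
9 | 1-benzyl 4-methyl (2Z)-2-[(triethylsilyl)oxy]but-2-enedioate (silyloxy cis to the CH–CO2Me ester) | COC(=O)/C=C(\O[Si](CC)(CC)CC)C(=O)OCc1ccccc1 | intermediate
10 | pyrrolidine N–C5–C6–C8–C7, endo adduct: C5 CO2tBu, C6 OSiEt3, C8 CO2Me and C7 aryl all on one face, C6 CO2Bn on the other | CC[Si](CC)(CC)O[C@]2(C(=O)OCc3ccccc3)[C@H](C(=O)OC(C)(C)C)N[C@H](c1ccc(O[Si](C(C)C)(C(C)C)C(C)C)cc1)[C@@H]2C(=O)OC | intermediate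
11 | pyrrolidine N–C5–C6–C8–C7, key-step precursor: C5 CO2tBu, C6 OSiEt3 and C7 aryl on one face (2,5-cis), C6 CO2Bn and C8 CO2Me on the other | CC[Si](CC)(CC)O[C@]2(C(=O)OCc3ccccc3)[C@H](C(=O)OC(C)(C)C)N[C@H](c1ccc(O[Si](C(C)C)(C(C)C)C(C)C)cc1)[C@H]2C(=O)OC | intermediate
12 | 1,1-diazene (N-nitrene) of 11 (not isolated) | CC[Si](CC)(CC)O[C@]2(C(=O)OCc3ccccc3)[C@H](C(=O)OC(C)(C)C)[N+](=[N-])[C@H](c1ccc(O[Si](C(C)C)(C(C)C)C(C)C)cc1)[C@H]2C(=O)OC | intermediate
13 | singlet 1,4-biradical at C5 and C7 (not isolated) | CC[Si](CC)(CC)O[C@](C(=O)OCc3ccccc3)([CH]C(=O)OC(C)(C)C)[C@H](C(=O)OC)[CH]c1ccc(O[Si](C(C)C)(C(C)C)C(C)C)cc1 | intermediate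
14 | cyclobutane C5–C6–C8–C7, key-step product: C5 CO2tBu, C6 OSiEt3 and C7 aryl on one face, C6 CO2Bn and C8 CO2Me on the other | CC[Si](CC)(CC)O[C@]2(C(=O)OCc3ccccc3)[C@H](C(=O)OC(C)(C)C)[C@H](c1ccc(O[Si](C(C)C)(C(C)C)C(C)C)cc1)[C@H]2C(=O)OC | intermediate
15 | tert-butyl acetoacetate | CC(=O)CC(=O)OC(C)(C)C | starting material
16 | dilithium dianion of tert-butyl acetoacetate (not isolated) | [Li+].[Li+].C=C([O-])C=C([O-])OC(C)(C)C | intermediate
17 | cyclobutane as 14 with C8 bearing C(=O)CH2C(=O)CH2CO2tBu | CC[Si](CC)(CC)O[C@]2(C(=O)OCc3ccccc3)[C@H](C(=O)OC(C)(C)C)[C@H](c1ccc(O[Si](C(C)C)(C(C)C)C(C)C)cc1)[C@H]2C(=O)CC(=O)CC(=O)OC(C)(C)C | intermediate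
18 | acylketene from 17 (not isolated) | CC[Si](CC)(CC)O[C@]2(C(=O)OCc3ccccc3)[C@H](C(=O)OC(C)(C)C)[C@H](c1ccc(O[Si](C(C)C)(C(C)C)C(C)C)cc1)[C@H]2C(=O)CC(=O)C=C=O | intermediate
19 | cyclobutane as 14 with C8 bearing 4-hydroxy-2-oxo-2H-pyran-6-yl | CC[Si](CC)(CC)O[C@]2(C(=O)OCc3ccccc3)[C@H](C(=O)OC(C)(C)C)[C@H](c1ccc(O[Si](C(C)C)(C(C)C)C(C)C)cc1)[C@H]2C4=CC(O)=CC(=O)O4 | intermediate
20 | cyclobutane as 14 with C8 bearing 4-methoxy-2-oxo-2H-pyran-6-yl | CC[Si](CC)(CC)O[C@]2(C(=O)OCc3ccccc3)[C@H](C(=O)OC(C)(C)C)[C@H](c1ccc(O[Si](C(C)C)(C(C)C)C(C)C)cc1)[C@H]2C4=CC(OC)=CC(=O)O4 | intermediate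
21 | cis-hydroxy acid: C5 CO2H, C6 OH and C7 aryl on one face, C6 CO2Bn and C8 methoxypyranonyl on the other | O[C@]2(C(=O)OCc3ccccc3)[C@H](C(=O)O)[C@H](c1ccc(O[Si](C(C)C)(C(C)C)C(C)C)cc1)[C@H]2C4=CC(OC)=CC(=O)O4 | intermediate
22 | Meldrum's acid (2,2-dimethyl-1,3-dioxane-4,6-dione) | CC1(C)OC(=O)CC(=O)O1 | starting material
23 | acyl Meldrum's acid of 21, enol form (not isolated) | O[C@]2(C(=O)OCc3ccccc3)[C@H](C(O)=C5C(=O)OC(C)(C)OC5=O)[C@H](c1ccc(O[Si](C(C)C)(C(C)C)C(C)C)cc1)[C@H]2C4=CC(OC)=CC(=O)O4 | intermediate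
24 | acylketene from 23 (not isolated) | O[C@]2(C(=O)OCc3ccccc3)[C@H](C(=O)C=C=O)[C@H](c1ccc(O[Si](C(C)C)(C(C)C)C(C)C)cc1)[C@H]2C4=CC(OC)=CC(=O)O4 | intermediate
25 | cis-fused β-keto lactone, benzyl 3,5-dioxo-2-oxabicyclo[4.2.0]octane-1-carboxylate with 7-aryl and 8-methoxypyranonyl (ring configuration as in 35) | O=C1CC(=O)O[C@]2(C(=O)OCc3ccccc3)[C@H]1[C@H](c1ccc(O[Si](C(C)C)(C(C)C)C(C)C)cc1)[C@H]2C4=CC(OC)=CC(=O)O4 | intermediate
26 | benzyl 5-methoxy-8-(4-methoxy-2-oxo-2H-pyran-6-yl)-3-oxo-7-[4-(triisopropylsilyloxy)phenyl]-2-oxabicyclo[4.2.0]oct-4-ene-1-carboxylate (ring configuration as in 35) | COC1=CC(=O)O[C@]2(C(=O)OCc3ccccc3)[C@H]1[C@H](c1ccc(O[Si](C(C)C)(C(C)C)C(C)C)cc1)[C@H]2C4=CC(OC)=CC(=O)O4 | intermediate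
27 | the 1-carboxylic acid corresponding to 26 | COC1=CC(=O)O[C@]2(C(=O)O)[C@H]1[C@H](c1ccc(O[Si](C(C)C)(C(C)C)C(C)C)cc1)[C@H]2C4=CC(OC)=CC(=O)O4 | intermediate
28 | the 1-(hydroxymethyl) compound corresponding to 26 | COC1=CC(=O)O[C@]2(CO)[C@H]1[C@H](c1ccc(O[Si](C(C)C)(C(C)C)C(C)C)cc1)[C@H]2C4=CC(OC)=CC(=O)O4 | intermediate
29 | the 1-carbaldehyde corresponding to 26 | COC1=CC(=O)O[C@]2(C=O)[C@H]1[C@H](c1ccc(O[Si](C(C)C)(C(C)C)C(C)C)cc1)[C@H]2C4=CC(OC)=CC(=O)O4 | intermediate
30 | {4-[(triisopropylsilyl)oxy]phenyl}methanol | CC(C)[Si](C(C)C)(C(C)C)Oc1ccc(CO)cc1 | intermediate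
31 | 1-phenyl-5-({4-[(triisopropylsilyl)oxy]benzyl}sulfanyl)-1H-tetrazole | CC(C)[Si](C(C)C)(C(C)C)Oc1ccc(CSc2nnnn2-c2ccccc2)cc1 | intermediate
32 | 1-phenyl-5-({4-[(triisopropylsilyl)oxy]benzyl}sulfonyl)-1H-tetrazole | CC(C)[Si](C(C)C)(C(C)C)Oc1ccc(CS(=O)(=O)c2nnnn2-c2ccccc2)cc1 | intermediate
33 | potassium salt of the α-sulfonyl carbanion of 32 (not isolated) | [K+].CC(C)[Si](C(C)C)(C(C)C)Oc1ccc([CH-]S(=O)(=O)c2nnnn2-c2ccccc2)cc1 | intermediate
34 | bis(triisopropylsilyl) ether of 35 (E styryl; ring configuration as in 35) | COC1=CC(=O)O[C@]2(/C=C/c3ccc(O[Si](C(C)C)(C(C)C)C(C)C)cc3)[C@H]1[C@H](c1ccc(O[Si](C(C)C)(C(C)C)C(C)C)cc1)[C@H]2C4=CC(OC)=CC(=O)O4 | intermediate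
35 | (1R,6S,7S,8S)-7-(4-hydroxyphenyl)-1-[(E)-2-(4-hydroxyphenyl)ethenyl]-5-methoxy-8-(4-methoxy-2-oxo-2H-pyran-6-yl)-2-oxabicyclo[4.2.0]oct-4-en-3-one | COC1=CC(=O)O[C@]2(/C=C/c3ccc(O)cc3)[C@H]1[C@H](c1ccc(O)cc1)[C@H]2c1cc(OC)cc(=O)o1 | target

**Step count and risks**

Total: 21 steps in three converging branches. Longest linear sequence: 16 steps (1, 2, 5–16, 20, 21).

Steps most likely to fail:

1. Step 7. The 1,4-biradical may cleave the C6–C8 bond (to a cinnamate and a silyloxybutenedioate) faster than it closes at 80 °C, and the iodane may oxidise the silyloxyarene or the ammonia may attack the esters. Fallback: setting out from 11, the amine would be treated with the anomeric amide N-(benzyloxy)-N-(pivaloyloxy)-4-(trifluoromethyl)benzamide in THF at 45 °C. Substitution at the amide nitrogen and rearrangement should give the same diazene 12 without oxidant or ammonia and at lower temperature; loss of N2 returns the route at 14. No new isolable compound lies on this path.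

2. Step 5. Michael addition of the silver ylide to the donor-substituted, trisubstituted alkene may be slow, the Michael adduct may lose silanolate instead of closing by Mannich reaction, and facial selectivity under the chiral catalyst may be poor. Fallback: setting out from 4 and 9, the ylide would be generated stoichiometrically as its N-lithio aza-enolate (LiBr, DBU, THF, or LiN(iPr)2 at −78 °C). This much more nucleophilic species should undergo the Michael–Mannich annulation to the racemic endo pyrrolidine F1. Epimerisation as in step 6 would give the racemic precursor F2, whose enantiomers would be separated by preparative chromatography on a chiral stationary phase, and the route is rejoined at 11.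

3. Step 6. The C8 ester enolate may expel triethylsilanolate from C6 (E1cB, giving the 2,5-dihydropyrrole diester) in competition with reprotonation. Fallback: setting out from 10, the triethylsilyl ether would be cleaved (HF·pyridine, THF, 0 °C) to the tertiary alcohol F3, whose β-leaving group is hydroxide and is not expelled by an amidine base. DBU epimerisation should then give the C8-epimeric alcohol F4, and re-silylation (Et3SiOSO2CF3, 2,6-lutidine, CH2Cl2) returns the route at 11.

**Further compounds**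

F0 | step 7 | none | none
F1 | step 5 | racemic endo pyrrolidine (10 and its enantiomer) | CC[Si](CC)(CC)O[C@]2(C(=O)OCc3ccccc3)[C@H](C(=O)OC(C)(C)C)N[C@H](c1ccc(O[Si](C(C)C)(C(C)C)C(C)C)cc1)[C@@H]2C(=O)OC.CC[Si](CC)(CC)O[C@@]2(C(=O)OCc3ccccc3)[C@@H](C(=O)OC(C)(C)C)N[C@@H](c1ccc(O[Si](C(C)C)(C(C)C)C(C)C)cc1)[C@H]2C(=O)OC
F2 | step 5 | racemic C8-epimerised pyrrolidine (11 and its enantiomer) | CC[Si](CC)(CC)O[C@]2(C(=O)OCc3ccccc3)[C@H](C(=O)OC(C)(C)C)N[C@H](c1ccc(O[Si](C(C)C)(C(C)C)C(C)C)cc1)[C@H]2C(=O)OC.CC[Si](CC)(CC)O[C@@]2(C(=O)OCc3ccccc3)[C@@H](C(=O)OC(C)(C)C)N[C@@H](c1ccc(O[Si](C(C)C)(C(C)C)C(C)C)cc1)[C@@H]2C(=O)OC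
F3 | step 6 | tertiary alcohol from 10 (C6 OH; C8 ester cis to aryl) | O[C@]2(C(=O)OCc3ccccc3)[C@H](C(=O)OC(C)(C)C)N[C@H](c1ccc(O[Si](C(C)C)(C(C)C)C(C)C)cc1)[C@@H]2C(=O)OC
F4 | step 6 | C8 epimer of F3 (C8 ester trans to aryl) | O[C@]2(C(=O)OCc3ccccc3)[C@H](C(=O)OC(C)(C)C)N[C@H](c1ccc(O[Si](C(C)C)(C(C)C)C(C)C)cc1)[C@H]2C(=O)OC
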